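## Retrosynthetic overview
1. Only the central carbocycle (ring B) has to be built, since both arenes are bought. It is closed last: C2–C7' Friedel–Crafts closure of a (Z)-homoallylic benzylic alcohol, then saturation of C7=C8 and loss of both MOM groups in the same flask.
2. C1–C7: nickel-catalysed coupling of a syringyl Grignard reagent at the vinylic C–O bond of an enol carbamate.
3. C7'–C8' (key bond): a chiral titanated tiglyl carbamate, which is a homoenolate (d3) equivalent of 2-methylbutanal, attacks O-MOM-vanillin. This joins two carbons that are both natural acceptors (the β-carbon of an enal and a C=O carbon) and sets C8'.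
4. Stereochemical relay: C8' (reagent control), then C7' (trans, set at ring closure), then C8 (methyl cis to the C8' methyl, set by axial protonation).

Assumption: lignan locants are used in the discussion (C1–C9 for the syringyl half, C1'–C9' for the guaiacyl half). Compounds 1, 3, 5 and (+)-sparteine are taken as catalogue chemicals.

## Route

**Step 1**
Reactants: 1 (E)-2-methylbut-2-en-1-ol (tiglyl alcohol)
Product: 2 (E)-2-methylbut-2-en-1-yl N,N-diisopropylcarbamate
Conditions: NaH, i-Pr2NCOCl, THF, 0 °C → reflux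
Reagents that add atoms: N,N-diisopropylcarbamoyl chloride, CC(C)N(C(C)C)C(=O)Cl
Why: O-carbamoylation (acyl substitution) of the sodium alkoxide installs the hindered carbamate that later directs lithiation, resists attack by s-BuLi and serves as the vinylic leaving group, and it leaves the (E)-alkene untouched.

**Step 2**
Reactants: 3 vanillin
Product: 4 3-methoxy-4-(methoxymethoxy)benzaldehyde
Conditions: MOMCl, K2CO3, acetone, 0 °C → rt
Reagents that add atoms: chloromethyl methyl ether, COCCl
Why: Williamson-type O-alkylation of the phenoxide gives a MOM acetal that is inert to organotitanium and Grignard reagents and falls off in the final acid step without a step of its own.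

**Step 3**
Reactants: 5 4-bromo-2,6-dimethoxyphenol
Product: 6 5-bromo-1,3-dimethoxy-2-(methoxymethoxy)benzene
Conditions: NaH, MOMCl, DMF, 0 °C → rt
Reagents that add atoms: chloromethyl methyl ether, COCCl
Why: Williamson-type O-alkylation of the hindered sodium phenoxide removes the acidic proton, so the aryl bromide can be turned into a Grignard reagent.

**Step 4 (key step)**
Reactants: 2 (E)-2-methylbut-2-en-1-yl N,N-diisopropylcarbamate; 4 3-methoxy-4-(methoxymethoxy)benzaldehyde
Product: 9 (1Z,3R,4R)-4-hydroxy-4-[3-methoxy-4-(methoxymethoxy)phenyl]-2,3-dimethylbut-1-en-1-yl N,N-diisopropylcarbamate, via lithiated carbamate 7 (not isolated), via allyltitanium 8 (not isolated)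
Conditions: s-BuLi, (+)-sparteine, toluene, −78 °C; ClTi(OiPr)3, −78 °C; then 4, −78 → −40 °C; aq NH4Cl
Reagents that add atoms: none
Why: Hoppe asymmetric homoaldol reaction, in which carbamate-directed deprotonation by s-BuLi/(+)-sparteine gives (R)-7 (the mirror image of the sense known for (−)-sparteine with crotyl and cycloalk-1-enylmethyl carbamates), Li→Ti exchange with inversion gives (S)-8, and this chiral homoenolate equivalent adds through its γ-carbon (C8', the β-carbon of the latent C7 aldehyde) to the aldehyde carbon C7' via a chair Zimmerman–Traxler transition state (aryl and C9' methyl equatorial, OCb axial), setting C8' as R and C7' as R (anti) and leaving the (Z)-enol carbamate.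

**Step 5**
Reactants: 9 (1Z,3R,4R)-homoaldol adduct; 6 5-bromo-1,3-dimethoxy-2-(methoxymethoxy)benzene
Product: 11 (1R,2R,3Z)-4-[3,5-dimethoxy-4-(methoxymethoxy)phenyl]-1-[3-methoxy-4-(methoxymethoxy)phenyl]-2,3-dimethylbut-3-en-1-ol, via aryl Grignard 10 (not isolated)
Conditions: 6, Mg, THF, reflux; then 9 (3 equiv of 10 per 9), Ni(acac)2 (10 mol %), THF/Et2O, 0 °C → rt
Reagents that add atoms: none
Why: Kumada–Corriu-type C–O cross-coupling, in which the first equivalent of 10 only deprotonates the carbinol, zerovalent nickel (formed from Ni(acac)2 and 10) inserts into the vinylic C–OCb bond, and aryl transfer with reductive elimination proceeds with retention, so the aryl group ends up cis to C8' (Z) as ring closure requires, no stereocentre is touched, and aryl–OMe, MOM and the magnesium alkoxide are inert to this phosphine-free catalyst at room temperature.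

**Step 6**
Reactants: 11 (1R,2R,3Z)-alkenol
Product: 14 (−)-(7'R,8R,8'R)-4,4'-dihydroxy-3,3',5-trimethoxy-2,7'-cyclolignan, via dihydronaphthalene 12 (not isolated), via tetralin bis-MOM ether 13 (not isolated)
Conditions: TFA, CH2Cl2, −20 °C, 15 min; then Et3SiH (6 equiv), more TFA, −20 °C → rt, Ar
Reagents that add atoms: none
Why: Intramolecular Friedel–Crafts alkylation, Kursanov–Parnes ionic hydrogenation and MOM acidolysis in one flask, in which ionisation of the p-alkoxybenzylic alcohol erases C7', the (Z)-held, doubly OMe-activated C2 closes ring B with the aryl group trans to the C8' methyl (both pseudoaxial, avoiding the peri C3-OMe and A(1,2) strain with the C8 methyl) to give 12, reversible protonation of C8 anti to the pseudoaxial C8' methyl places the C8 methyl equatorial and cis to it (the trans epimer would need a syn-diaxial aryl/methyl pair or an equatorial aryl pressed against the peri OMe), Et3SiH quenches the C7 benzylic cation to give 13, and the MeOCH2+ ions released on warming are reduced to Me2O instead of alkylating the arenes.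

## Compound list
1 | (E)-2-methylbut-2-en-1-ol | C/C=C(\C)CO | starting material
2 | (E)-2-methylbut-2-en-1-yl N,N-diisopropylcarbamate | C/C=C(\C)COC(=O)N(C(C)C)C(C)C | intermediate
3 | vanillin | COc1cc(C=O)ccc1O | starting material
4 | 3-methoxy-4-(methoxymethoxy)benzaldehyde | COCOc1ccc(C=O)cc1OC | intermediate
5 | 4-bromo-2,6-dimethoxyphenol | COc1cc(Br)cc(OC)c1O | starting material
6 | 5-bromo-1,3-dimethoxy-2-(methoxymethoxy)benzene | COCOc1c(OC)cc(Br)cc1OC | intermediate
7 | (1R,2E)-1-(N,N-diisopropylcarbamoyloxy)-2-methylbut-2-en-1-yllithium, held as its (+)-sparteine complex (diamine not drawn) | [Li][C@@H](OC(=O)N(C(C)C)C(C)C)/C(C)=C/C | intermediate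
8 | (1S,2E)-[1-(N,N-diisopropylcarbamoyloxy)-2-methylbut-2-en-1-yl]tris(propan-2-olato)titanium | CC(C)O[Ti](OC(C)C)(OC(C)C)[C@H](OC(=O)N(C(C)C)C(C)C)/C(C)=C/C | intermediate
9 | (1Z,3R,4R)-4-hydroxy-4-[3-methoxy-4-(methoxymethoxy)phenyl]-2,3-dimethylbut-1-en-1-yl N,N-diisopropylcarbamate | COCOc1ccc(cc1OC)[C@H](O)[C@H](C)/C(C)=C\OC(=O)N(C(C)C)C(C)C | intermediate
10 | [3,5-dimethoxy-4-(methoxymethoxy)phenyl]magnesium bromide | COCOc1c(OC)cc([Mg]Br)cc1OC | intermediate
11 | (1R,2R,3Z)-4-[3,5-dimethoxy-4-(methoxymethoxy)phenyl]-1-[3-methoxy-4-(methoxymethoxy)phenyl]-2,3-dimethylbut-3-en-1-ol | COCOc1ccc(cc1OC)[C@H](O)[C@H](C)/C(C)=C\c1cc(OC)c(OCOC)c(OC)c1 | intermediate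
12 | (1R,2S)-6,8-dimethoxy-7-(methoxymethoxy)-1-[3-methoxy-4-(methoxymethoxy)phenyl]-2,3-dimethyl-1,2-dihydronaphthalene | COCOc1ccc(cc1OC)[C@@H]1c2c(OC)c(OCOC)c(OC)cc2C=C(C)[C@H]1C | intermediate
13 | (1R,2R,3R)-6,8-dimethoxy-7-(methoxymethoxy)-1-[3-methoxy-4-(methoxymethoxy)phenyl]-2,3-dimethyl-1,2,3,4-tetrahydronaphthalene | COCOc1ccc(cc1OC)[C@@H]1c2c(OC)c(OCOC)c(OC)cc2C[C@@H](C)[C@H]1C | intermediate
14 | (−)-(7'R,8R,8'R)-4,4'-dihydroxy-3,3',5-trimethoxy-2,7'-cyclolignan = (6R,7R,8R)-8-(4-hydroxy-3-methoxyphenyl)-1,3-dimethoxy-6,7-dimethyl-5,6,7,8-tetrahydronaphthalen-2-ol | COc1cc([C@@H]2c3c(cc(OC)c(O)c3OC)C[C@@H](C)[C@H]2C)ccc1O | target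

## Count and risks
Total steps: 6. Longest linear sequence: 4 (steps 1, 4, 5, 6).

**Step 4.** The risk is the level and sense of enantioselection with the acyclic 2-methyl-substituted carbamate. The fallback sets out from 2 (with 4) and comes back at 9.
- The chiral diamine is given up. Compound 2 is lithiated with s-BuLi/TMEDA and titanated with ClTi(OiPr)3, so that 7 and 8 form together with their mirror images (1S,2E)-1-(N,N-diisopropylcarbamoyloxy)-2-methylbut-2-en-1-yllithium F1 and (1R,2E)-[1-(N,N-diisopropylcarbamoyloxy)-2-methylbut-2-en-1-yl]tris(propan-2-olato)titanium F2.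
- Addition to 4 gives the racemic (Z)-anti adduct, that is 9 plus (1Z,3S,4S)-4-hydroxy-4-[3-methoxy-4-(methoxymethoxy)phenyl]-2,3-dimethylbut-1-en-1-yl N,N-diisopropylcarbamate F3.
- An acylative kinetic resolution follows, using propanoic anhydride, i-Pr2NEt and (S)-2-phenyl-2,3-dihydroimidazo[2,1-b][1,3]benzothiazole (the antipode that acylates (S)-1-arylalkanols faster). It converts F3 into (1S,2S,3Z)-4-(N,N-diisopropylcarbamoyloxy)-1-[3-methoxy-4-(methoxymethoxy)phenyl]-2,3-dimethylbut-3-en-1-yl propanoate F4.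
- Unreacted 9 is separated by chromatography. Because C7' and C8' are locked anti, resolving the carbinol centre also resolves C8'.

**Step 5.** The risk is sluggish C–O insertion at the trisubstituted enol carbamate. The fallback sets out from 9 (with 10) and comes back at 12. It uses the latent aldehyde as a carbonyl group instead of using the C–O bond as a coupling handle.
- MeLi (about 4 equiv, Et2O, 0 °C) cleaves the enol carbamate to the aldehyde enolate. Aqueous quench gives (4R,5R)-5-[3-methoxy-4-(methoxymethoxy)phenyl]-3,4-dimethyloxolan-2-ol F5.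
- Grignard reagent 10 adds to the open form of F5 to give (1R,2R)-4-[3,5-dimethoxy-4-(methoxymethoxy)phenyl]-1-[3-methoxy-4-(methoxymethoxy)phenyl]-2,3-dimethylbutane-1,4-diol F6.
- In TFA/CH2Cl2 at −20 °C, without silane at first, the better-stabilised C7' cation is trapped by the more nucleophilic trioxygenated ring. This gives (3S,4R)-5,7-dimethoxy-6-(methoxymethoxy)-4-[3-methoxy-4-(methoxymethoxy)phenyl]-2,3-dimethyl-1,2,3,4-tetrahydronaphthalen-1-ol F7, which dehydrates to 12.
- The undefined C7 and C8 centres of F5 to F7 are erased in 12. Et3SiH is then added as in step 6.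

**Step 6.** The risks are the facial selectivity of C8 protonation and side reactions of the styrene in acid. The fallback sets out from 11 and comes back at 13. The order is inverted, so C8 is set on the open chain before the ring is closed.
- Heterogeneous hydrogenation (H2 1 atm, 5% Pt/C, EtOAc, trace Et3N) acts on the (Z)-alkene. A(1,3) strain with the cis aryl group holds H-8' in the alkene plane.
- Hydrogen is therefore delivered from the face carrying the small C9' methyl, anti to the bulky CH(OH)Ar group. The product is (1R,2R,3R)-4-[3,5-dimethoxy-4-(methoxymethoxy)phenyl]-1-[3-methoxy-4-(methoxymethoxy)phenyl]-2,3-dimethylbutan-1-ol F8.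
- HCl in MeOH (40 °C) then ionises the carbinol, closes ring B trans to give 13, and methanolyses the MOM groups to give 14.

## Further compounds
F1 | step 4 | (1S,2E)-1-(N,N-diisopropylcarbamoyloxy)-2-methylbut-2-en-1-yllithium (enantiomer of 7, TMEDA complex) | [Li][C@H](OC(=O)N(C(C)C)C(C)C)/C(C)=C/C
F2 | step 4 | (1R,2E)-[1-(N,N-diisopropylcarbamoyloxy)-2-methylbut-2-en-1-yl]tris(propan-2-olato)titanium (enantiomer of 8) | CC(C)O[Ti](OC(C)C)(OC(C)C)[C@@H](OC(=O)N(C(C)C)C(C)C)/C(C)=C/C
F3 | step 4 | (1Z,3S,4S)-4-hydroxy-4-[3-methoxy-4-(methoxymethoxy)phenyl]-2,3-dimethylbut-1-en-1-yl N,N-diisopropylcarbamate (enantiomer of 9) | COCOc1ccc(cc1OC)[C@@H](O)[C@@H](C)/C(C)=C\OC(=O)N(C(C)C)C(C)C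
F4 | step 4 | (1S,2S,3Z)-4-(N,N-diisopropylcarbamoyloxy)-1-[3-methoxy-4-(methoxymethoxy)phenyl]-2,3-dimethylbut-3-en-1-yl propanoate | COCOc1ccc(cc1OC)[C@@H](OC(=O)CC)[C@@H](C)/C(C)=C\OC(=O)N(C(C)C)C(C)C
F5 | step 5 | (4R,5R)-5-[3-methoxy-4-(methoxymethoxy)phenyl]-3,4-dimethyloxolan-2-ol (mixture at C2 and C3) | COCOc1ccc(cc1OC)[C@@H]1OC(O)C(C)[C@H]1C
F6 | step 5 | (1R,2R)-4-[3,5-dimethoxy-4-(methoxymethoxy)phenyl]-1-[3-methoxy-4-(methoxymethoxy)phenyl]-2,3-dimethylbutane-1,4-diol (mixture at C3 and C4) | COCOc1ccc(cc1OC)[C@H](O)[C@H](C)C(C)C(O)c1cc(OC)c(OCOC)c(OC)c1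
F7 | step 5 | (3S,4R)-5,7-dimethoxy-6-(methoxymethoxy)-4-[3-methoxy-4-(methoxymethoxy)phenyl]-2,3-dimethyl-1,2,3,4-tetrahydronaphthalen-1-ol (mixture at C1 and C2) | COCOc1ccc(cc1OC)[C@@H]1c2c(OC)c(OCOC)c(OC)cc2C(O)C(C)[C@H]1C
F8 | step 6 | (1R,2R,3R)-4-[3,5-dimethoxy-4-(methoxymethoxy)phenyl]-1-[3-methoxy-4-(methoxymethoxy)phenyl]-2,3-dimethylbutan-1-ol | COCOc1ccc(cc1OC)[C@H](O)[C@H](C)[C@H](C)Cc1cc(OC)c(OCOC)c(OC)c1
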